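Slowness is the first thing we read for: the violet run reads 77% at 5.00 min and 77% at 6.00 min, but with a scatter of 1.5 percentage points these two readings do not tell a stop from a slow rise. Starting material and partner give target, and capture agent and protic impurity are charged beside them.

in all of them: starting material 0.20 M

| flask | partner | capture agent | protic impurity | temperature | remark | time |
|---|---|---|---|---|---|---|
| blue | 0.20 M | 0.020 M | 0.060 M | 25 °C | run made earlier |  |
| violet | 0.60 M | 0.020 M | 0.060 M | 25 °C | run made earlier |  |
| north-west | 0.300 M | 0.0300 M | 0.0600 M |  | at 45 °C throughout | 30 min |
| south-east | 0.300 M | 0.0200 M | 0.0600 M |  | at 25 °C until 6.0 min, from then on at 45 °C | 30 min |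

| run | time / min | target / % |
|---|---|---|
| blue | 1.50 | 14 |
| blue | 3.00 | 38 |
| blue | 5.00 | 56 |
| blue | 6.00 | 61 |
| violet | 1.50 | 32 |
| violet | 3.00 | 62 |
| violet | 5.00 | 77 |
| violet | 6.00 | 77 |

(standard deviation of a reading: 1.5 percentage points)

- the earlier runs do not show what temperature does; that part of a forecast is a guess
- no earlier run changes the charge of capture agent; that part of a forecast is a guess

* the flask that ends with the higher amount of target, in percent of the starting material charged, or "neither" when 2 percentage points or less lies between them (north-west / south-east / neither)
* final target, as a percentage of the starting material charged, in north-west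
* final target, as a percentage of the starting material charged, in south-east

1. We must choose the next run, and we choose it by where it stops. Speed comes second.

2. For north-west we reckon 85.0%. That is the ceiling C: the smaller of two shares. One share is partner over starting material. The other is one minus the excess of protic impurity over capture agent, taken over starting material. It assumes that capture agent cancels impurity one for one, which no earlier run tests.

3. For south-east the same reckoning gives 80.0%. The partner share is 150% in both flasks, larger than either ceiling, so the impurity share sets C in both.

4. The gap is 5 points, wider than the margin of 2 points. So on this reckoning we would run north-west, and that choice rests on the one-for-one assumption. The two flasks also differ in temperature, which C does not count.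

The forecast also says north-west, with 83% for north-west and 78% for south-east. Both sit a little under our ceilings, and it says “The temperature effect on the loss and the capture stoichiometry are guesses”.

The flasks give north-west: north-west ends at 85.5% and south-east at 80.2%.

    starting material → open intermediate (k = 0.00850 s⁻¹, Ea = 93.0 kJ mol⁻¹)
    partner → second intermediate (k = 0.00410 s⁻¹, Ea = 82.0 kJ mol⁻¹)
    open intermediate + second intermediate → target (k = 0.260 L mol⁻¹ s⁻¹, Ea = 61.0 kJ mol⁻¹)
    2 second intermediate → homo product (k = 0.00860 L mol⁻¹ s⁻¹, Ea = 43.0 kJ mol⁻¹)
    open intermediate + capture agent → trapped intermediate (k = 0.0830 L mol⁻¹ s⁻¹, Ea = 48.0 kJ mol⁻¹)
    starting material + protic impurity → quenched substrate (k = 0.0300 L mol⁻¹ s⁻¹, Ea = 58.0 kJ mol⁻¹)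
    (constants at 25 °C)

In north-west at 0.353 min, starting material went to open intermediate 15 times as fast as to quenched substrate. C stood at 85.0% and north-west at 85.5%, but its loss is two products, quenched substrate 7.10% and trapped intermediate 7.45%, and in the equations capture agent does not react with protic impurity. So the near match does not bear out the one-for-one assumption, and the lead of north-west over south-east is not shown to come from its capture agent, since the two flasks differ in temperature as well.

Now take the neighbour of north-west with 0.80 M of starting material. Its partner share is 37.5% and its impurity share 96.2%, so C is 37.5%, with partner as limiting reagent. That neighbour ends at 37.5% target, with 0% of its partner left and 53.8% standing as open intermediate.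

Readings and results were computed for substances that don't exist; the scatter is artificial.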